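**Strategy.** The polyene is cut at the C10′–C11′ single bond (carotenoid numbering), the sp2–sp2 bond four carbons out from C6′ of the epsilon ring, between the trisubstituted C9′=C10′ and the disubstituted C11′=C12′ olefins. Since both carbons are olefinic CH termini, a Suzuki–Miyaura coupling forms this bond with retention on both sides: the C26 (E)-alkenyl boronate 13 (beta ring, C3 palmitate, boron on C11′) and the C14 (E)-dienyl iodide 22 (epsilon ring, C3′ palmitate, iodine on C10′) give helenien directly, in the last step, with all three stereocentres and both esters in place. C3 is set by transfer hydrogenation, C6′ is bought, C3′ by CBS reduction.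

Key step: step 15

Remark on numbering: unprimed locants belong to the half with the beta ring (ring olefin C5=C6, chain C7–C15), primed locants to the half with the epsilon ring (ring olefin C4′=C5′, chain C7′–C15′).

Assumption: (R)-α-ionone 14 (the natural, dextrorotatory enantiomer) is taken as a purchasable single enantiomer; its stereocentre becomes C6′ and is never deprotonated on the route.

**Step 1**
Reactants: 1 ketoisophorone
Product: 2 (4S)-4-hydroxy-2,6,6-trimethylcyclohex-2-en-1-one ((S)-phorenol)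
Conditions: RuCl(p-cymene)[(S,S)-TsDPEN] (1 mol%), KOH (2 mol%), i-PrOH, 25 °C
Reagents that add atoms: none
Why: Noyori transfer hydrogenation reduces only the unhindered C4 carbonyl (the C1 carbonyl is shielded by the gem-dimethyl carbon and the C2 methyl), and the (S,S) catalyst, reading the olefinic flank as it reads an aryl group, should set the (S)-carbinol that becomes C3 of the beta ring.

**Step 2**
Reactants: 2 (S)-phorenol
Product: 3 (4S)-4-[(tert-butyldimethylsilyl)oxy]-2,6,6-trimethylcyclohex-2-en-1-one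
Conditions: TBSCl, imidazole, DMF, 25 °C
Reagents that add atoms: tert-butyldimethylsilyl chloride CC(C)(C)[Si](C)(C)Cl
Why: Standard silylation of a secondary alcohol, which masks the hydroxyl through the hydride, enolate, palladium and Grignard steps.

**Step 3**
Reactants: 3 silyl ether of (S)-phorenol
Product: 5 (4R)-4-[(tert-butyldimethylsilyl)oxy]-2,6,6-trimethylcyclohex-1-en-1-yl trifluoromethanesulfonate, via lithium enolate 4 (not isolated)
Conditions: LiBH(s-Bu)3, THF, −78 °C; then PhNTf2, −78 → 25 °C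
Reagents that add atoms: N-phenylbis(trifluoromethanesulfonimide) O=S(=O)(N(c1ccccc1)S(=O)(=O)C(F)(F)F)C(F)(F)F
Why: Conjugate reduction of the β-unsubstituted cyclohexenone by the bulky borohydride (1,2-attack is blocked by the flanking quaternary carbon) gives the tetrasubstituted enolate regiospecifically and O-triflation traps it as the enol triflate; the carbinol centre is untouched and only its descriptor changes from S to R.

**Step 4**
Reactants: 5 enol triflate
Product: 6 (3E)-4-[(4R)-4-[(tert-butyldimethylsilyl)oxy]-2,6,6-trimethylcyclohex-1-en-1-yl]but-3-en-2-one (silyl ether of (3R)-3-hydroxy-β-ionone)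
Conditions: methyl vinyl ketone, Pd(OAc)2 (5 mol%), PPh3 (10 mol%), Et3N, DMF, 70 °C
Reagents that add atoms: methyl vinyl ketone C=CC(C)=O
Why: Heck reaction, in which oxidative addition of the alkenyl triflate to zerovalent palladium, insertion of the enone at its unsubstituted terminus and β-hydride elimination should give the (E)-dienone.

**Step 5**
Reactants: 6 silyl ether of (3R)-3-hydroxy-β-ionone
Product: 7 (4E)-5-[(4R)-4-[(tert-butyldimethylsilyl)oxy]-2,6,6-trimethylcyclohex-1-en-1-yl]-3-methylpenta-1,4-dien-3-ol (both epimers at the new carbinol carbon)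
Conditions: CH2=CHMgBr, THF, −20 → 0 °C; aq NH4Cl
Reagents that add atoms: vinylmagnesium bromide C=C[Mg]Br
Why: 1,2-Addition of the vinyl Grignard reagent to the methyl ketone, as in the classical vinyl-β-ionol preparation; the new carbinol centre is formed as a mixture, which is irrelevant because step 6 destroys it.

**Step 6**
Reactants: 7 vinyl carbinol
Product: 8 [(2E,4E)-5-[(4R)-4-hydroxy-2,6,6-trimethylcyclohex-1-en-1-yl]-3-methylpenta-2,4-dien-1-yl]triphenylphosphonium bromide
Conditions: PPh3·HBr (1.5 equiv), MeOH, 25 → 40 °C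
Reagents that add atoms: triphenylphosphine hydrobromide [Br-].[PH+](c1ccccc1)(c1ccccc1)c1ccccc1
Why: Acid ionises the tertiary doubly allylic alcohol to a pentadienyl cation that PPh3 captures at the primary terminus (allylic transposition) to give the conjugated (E,E) phosphonium salt, while the acidic methanol also cleaves the silyl ether.

**Step 7**
Reactants: 8 C15 phosphonium bromide; 9 (2E,4E,6E)-2,7-dimethylocta-2,4,6-trienedial
Product: 11 (2E,4E,6E,8E,10E,12E)-13-[(4R)-4-hydroxy-2,6,6-trimethylcyclohex-1-en-1-yl]-2,7,11-trimethyltrideca-2,4,6,8,10,12-hexaenal, via phosphorus ylide 10 (not isolated)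
Conditions: 9 (2 equiv), NaOMe, CH2Cl2/MeOH, 0 °C; then I2 (cat.), CH2Cl2, 25 °C, diffuse light
Reagents that add atoms: none
Why: Wittig olefination of one aldehyde of the symmetrical dial (used in excess, the mono-adduct aldehyde being deactivated by the longer polyene) forms C11=C12, and iodine-catalysed equilibration should convert the hindered 11Z isomer into the all-E aldehyde.

**Step 8**
Reactants: 11 C25 hydroxy aldehyde
Product: 12 (1R)-3,5,5-trimethyl-4-[(1E,3E,5E,7E,9E,11E)-3,7,12-trimethyl-13-oxotrideca-1,3,5,7,9,11-hexaen-1-yl]cyclohex-3-en-1-yl hexadecanoate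
Conditions: palmitoyl chloride, pyridine, DMAP (cat.), CH2Cl2, 0 → 25 °C
Reagents that add atoms: palmitoyl chloride CCCCCCCCCCCCCCCC(=O)Cl
Why: DMAP-catalysed acylation of the secondary alcohol by the acid chloride, with retention at C3.

**Step 9**
Reactants: 12 C25 aldehyde palmitate
Product: 13 (1R)-3,5,5-trimethyl-4-[(1E,3E,5E,7E,9E,11E,13E)-3,7,12-trimethyl-14-(4,4,5,5-tetramethyl-1,3,2-dioxaborolan-2-yl)tetradeca-1,3,5,7,9,11,13-heptaen-1-yl]cyclohex-3-en-1-yl hexadecanoate
Conditions: Cl2CHBpin, CrCl2, LiI, THF, 25 °C, dark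
Reagents that add atoms: 2-(dichloromethyl)-4,4,5,5-tetramethyl-1,3,2-dioxaborolane ClC(Cl)B1OC(C)(C)C(C)(C)O1
Why: Takai–Utimoto borylolefination, in which the geminal dichromium reagent formed from the dihalomethylboronate and divalent chromium adds to the aldehyde and eliminates to the (E)-alkenyl boronate, adding C11′ while ester and polyene stay inert.

**Step 10**
Reactants: 14 (R)-α-ionone
Product: 17 (6R)-6-[(1E)-but-1-en-3-yn-1-yl]-1,5,5-trimethylcyclohex-1-ene, via dienyl diethyl phosphate 15 (not isolated), via lithium acetylide 16 (not isolated)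
Conditions: LiN(i-Pr)2, THF, −78 °C; ClP(O)(OEt)2, −78 → 25 °C; then LiN(i-Pr)2 (2.3 equiv), −78 → 25 °C; H2O
Reagents that add atoms: none
Why: Methyl ketone to alkyne conversion by enol phosphate elimination (kinetic enolisation at the methyl group, O-phosphorylation, base-induced loss of diethyl phosphate); the acetylide formed guards against a second deprotonation, so C6 should keep its configuration.

**Step 11**
Reactants: 17 enyne
Product: 18 (4R)-4-[(1E)-but-1-en-3-yn-1-yl]-3,5,5-trimethylcyclohex-2-en-1-one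
Conditions: Rh2(cap)4 (dirhodium tetracaprolactamate, 1 mol%), 70% aq t-BuOOH, 1,2-dichloroethane, 40 °C
Reagents that add atoms: tert-butyl hydroperoxide CC(C)(C)OO
Why: Rhodium-catalysed allylic oxidation (tert-butylperoxyl radical chain) should abstract hydrogen from the unhindered ring CH2 next to the olefin and deliver the enone, as in the oxidation of α-ionone to 3-oxo-α-ionone, leaving the hindered tertiary C–H and the alkyne alone under base-free conditions.

**Step 12**
Reactants: 18 enynone
Product: 19 (1R,4R)-4-[(1E)-but-1-en-3-yn-1-yl]-3,5,5-trimethylcyclohex-2-en-1-ol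
Conditions: (S)-2-methyl-CBS-oxazaborolidine (20 mol%), catecholborane, toluene, −78 °C
Reagents that add atoms: none
Why: Corey–Bakshi–Shibata reduction, in which the oxazaborolidine binds the carbonyl anti to the olefinic flank and delivers hydride to one face, so the (S) catalyst should give the (R)-carbinol (C3′) trans to the side chain, any cis epimer being removed by chromatography.

**Step 13**
Reactants: 19 enynol
Product: 21 (1R,4R)-4-[(1E,3E)-4-iodo-3-methylbuta-1,3-dien-1-yl]-3,5,5-trimethylcyclohex-2-en-1-ol, via alkenylalane 20 (not isolated)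
Conditions: AlMe3 (3.5 equiv), Cp2ZrCl2 (0.3 equiv), CH2Cl2, 0 → 25 °C; then I2, THF, −30 °C
Reagents that add atoms: trimethylaluminium C[Al](C)C; iodine II
Why: Negishi zirconium-catalysed carboalumination adds CH3 and Al syn across the terminal alkyne (methyl to the internal carbon, C9′), and iodinolysis of the alkenyl–aluminium bond with retention should give the (E)-iodide, the hydroxyl being carried as its aluminium alkoxide.

**Step 14**
Reactants: 21 hydroxy dienyl iodide
Product: 22 (1R,4R)-4-[(1E,3E)-4-iodo-3-methylbuta-1,3-dien-1-yl]-3,5,5-trimethylcyclohex-2-en-1-yl hexadecanoate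
Conditions: palmitoyl chloride, pyridine, DMAP (cat.), CH2Cl2, 0 °C
Reagents that add atoms: palmitoyl chloride CCCCCCCCCCCCCCCC(=O)Cl
Why: Acylation of the allylic alcohol under pyridine-buffered conditions, with retention at C3′.

**Step 15**
Reactants: 13 C26 alkenyl boronate; 22 C14 dienyl iodide
Product: 23 helenien ((3R,3′R,6′R)-lutein dipalmitate)
Conditions: Pd(OAc)2 (5 mol%), SPhos (10 mol%), K3PO4 (3 M aq), THF, 25 °C, dark, Ar
Reagents that add atoms: none
Why: Suzuki–Miyaura coupling in its alkenyl–alkenyl form, the closest known reaction type (polyene end-game couplings): zerovalent palladium generated from Pd(OAc)2 and SPhos adds oxidatively to the C10′–I bond of 22, the phosphate/hydroxide-activated boronate of 13 transmetalates C11′, and reductive elimination forms the C10′–C11′ sp2–sp2 bond. All three elementary steps retain configuration at olefinic carbon, so the 9′E and 11′E geometries built into the partners are carried into the product. No ring is closed and no stereocentre is formed; C3, C3′ and C6′ are bystanders (C6′–H is far too weakly acidic for phosphate). The selectivity needed is chemoselectivity for the alkenyl iodide over ionisation of the allylic C3′ palmitate on the epsilon ring and over ester hydrolysis; it is secured by the much faster oxidative addition of the unhindered (E)-iodide at room temperature, by the hindered trisubstituted C4′=C5′ olefin next to that ester and by the weak biphasic base. Light and oxygen are excluded to keep the polyene all-E.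

**Compound list**

1 | ketoisophorone (2,6,6-trimethylcyclohex-2-ene-1,4-dione) | CC1=CC(=O)CC(C)(C)C1=O | starting material
2 | (4S)-4-hydroxy-2,6,6-trimethylcyclohex-2-en-1-one | O[C@@H]1C=C(C)C(=O)C(C)(C)C1 | intermediate
3 | (4S)-4-[(tert-butyldimethylsilyl)oxy]-2,6,6-trimethylcyclohex-2-en-1-one | CC(C)(C)[Si](C)(C)O[C@@H]1C=C(C)C(=O)C(C)(C)C1 | intermediate
4 | lithium (4R)-4-[(tert-butyldimethylsilyl)oxy]-2,6,6-trimethylcyclohex-1-en-1-olate | CC(C)(C)[Si](C)(C)O[C@@H]1CC(C)=C(O[Li])C(C)(C)C1 | intermediate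
5 | (4R)-4-[(tert-butyldimethylsilyl)oxy]-2,6,6-trimethylcyclohex-1-en-1-yl trifluoromethanesulfonate | CC(C)(C)[Si](C)(C)O[C@@H]1CC(C)=C(OS(=O)(=O)C(F)(F)F)C(C)(C)C1 | intermediate
6 | (3E)-4-[(4R)-4-[(tert-butyldimethylsilyl)oxy]-2,6,6-trimethylcyclohex-1-en-1-yl]but-3-en-2-one | CC(C)(C)[Si](C)(C)O[C@@H]1CC(C)=C(/C=C/C(C)=O)C(C)(C)C1 | intermediate
7 | (4E)-5-[(4R)-4-[(tert-butyldimethylsilyl)oxy]-2,6,6-trimethylcyclohex-1-en-1-yl]-3-methylpenta-1,4-dien-3-ol, both epimers at the tertiary carbinol | CC(C)(C)[Si](C)(C)O[C@@H]1CC(C)=C(/C=C/C(C)(O)C=C)C(C)(C)C1 | intermediate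
8 | [(2E,4E)-5-[(4R)-4-hydroxy-2,6,6-trimethylcyclohex-1-en-1-yl]-3-methylpenta-2,4-dien-1-yl]triphenylphosphonium bromide | O[C@@H]1CC(C)=C(/C=C/C(C)=C/C[P+](c2ccccc2)(c2ccccc2)c2ccccc2)C(C)(C)C1.[Br-] | intermediate
9 | (2E,4E,6E)-2,7-dimethylocta-2,4,6-trienedial | O=C/C(C)=C/C=C/C=C(C)/C=O | starting material
10 | phosphorus ylide of 8 | O[C@@H]1CC(C)=C(/C=C/C(C)=C/C=P(c2ccccc2)(c2ccccc2)c2ccccc2)C(C)(C)C1 | intermediate
11 | (2E,4E,6E,8E,10E,12E)-13-[(4R)-4-hydroxy-2,6,6-trimethylcyclohex-1-en-1-yl]-2,7,11-trimethyltrideca-2,4,6,8,10,12-hexaenal | O[C@@H]1CC(C)=C(/C=C/C(C)=C/C=C/C(C)=C/C=C/C=C(C)/C=O)C(C)(C)C1 | intermediate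
12 | (1R)-3,5,5-trimethyl-4-[(1E,3E,5E,7E,9E,11E)-3,7,12-trimethyl-13-oxotrideca-1,3,5,7,9,11-hexaen-1-yl]cyclohex-3-en-1-yl hexadecanoate | CCCCCCCCCCCCCCCC(=O)O[C@@H]1CC(C)=C(/C=C/C(C)=C/C=C/C(C)=C/C=C/C=C(C)/C=O)C(C)(C)C1 | intermediate
13 | (1R)-3,5,5-trimethyl-4-[(1E,3E,5E,7E,9E,11E,13E)-3,7,12-trimethyl-14-(4,4,5,5-tetramethyl-1,3,2-dioxaborolan-2-yl)tetradeca-1,3,5,7,9,11,13-heptaen-1-yl]cyclohex-3-en-1-yl hexadecanoate | CCCCCCCCCCCCCCCC(=O)O[C@@H]1CC(C)=C(/C=C/C(C)=C/C=C/C(C)=C/C=C/C=C(C)/C=C/B2OC(C)(C)C(C)(C)O2)C(C)(C)C1 | intermediate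
14 | (R)-α-ionone, (3E)-4-[(1R)-2,6,6-trimethylcyclohex-2-en-1-yl]but-3-en-2-one | CC(=O)/C=C/[C@H]1C(C)=CCCC1(C)C | starting material
15 | diethyl (3E)-4-[(1R)-2,6,6-trimethylcyclohex-2-en-1-yl]buta-1,3-dien-2-yl phosphate | C=C(OP(=O)(OCC)OCC)/C=C/[C@H]1C(C)=CCCC1(C)C | intermediate
16 | lithium acetylide of 17 | [Li]C#C/C=C/[C@H]1C(C)=CCCC1(C)C | intermediate
17 | (6R)-6-[(1E)-but-1-en-3-yn-1-yl]-1,5,5-trimethylcyclohex-1-ene | C#C/C=C/[C@H]1C(C)=CCCC1(C)C | intermediate
18 | (4R)-4-[(1E)-but-1-en-3-yn-1-yl]-3,5,5-trimethylcyclohex-2-en-1-one | C#C/C=C/[C@H]1C(C)=CC(=O)CC1(C)C | intermediate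
19 | (1R,4R)-4-[(1E)-but-1-en-3-yn-1-yl]-3,5,5-trimethylcyclohex-2-en-1-ol | C#C/C=C/[C@H]1C(C)=C[C@H](O)CC1(C)C | intermediate
20 | (E)-alkenyl(dimethyl)alane from 19, with the oxygen as its dimethylaluminium alkoxide | C[Al](C)/C=C(C)/C=C/[C@H]1C(C)=C[C@H](O[Al](C)C)CC1(C)C | intermediate
21 | (1R,4R)-4-[(1E,3E)-4-iodo-3-methylbuta-1,3-dien-1-yl]-3,5,5-trimethylcyclohex-2-en-1-ol | I/C=C(C)/C=C/[C@H]1C(C)=C[C@H](O)CC1(C)C | intermediate
22 | (1R,4R)-4-[(1E,3E)-4-iodo-3-methylbuta-1,3-dien-1-yl]-3,5,5-trimethylcyclohex-2-en-1-yl hexadecanoate | I/C=C(C)/C=C/[C@H]1C(C)=C[C@H](OC(=O)CCCCCCCCCCCCCCC)CC1(C)C | intermediate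
23 | helenien, (3R,3′R,6′R)-lutein dipalmitate | CCCCCCCCCCCCCCCC(=O)O[C@@H]1CC(C)=C(/C=C/C(C)=C/C=C/C(C)=C/C=C/C=C(C)/C=C/C=C(C)/C=C/[C@H]2C(C)=C[C@H](OC(=O)CCCCCCCCCCCCCCC)CC2(C)C)C(C)(C)C1 | target

**Step count.** Total: 15 steps. Longest linear sequence: 10 steps (steps 1–9, then step 15); the other branch is 6 steps (steps 10–14, then step 15).

**Steps most likely to fail**

Step 11. The radical oxidation may be unselective: hydrogen abstraction at the doubly allylic C–H or the ring methyl, or radical addition to the enyne, would lower conversion to the enone and could erode the C6′ centre.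

Step 12. Facial selectivity may be poor, because the catalyst has to tell the olefinic flank from a methylene next to a quaternary carbon, leaving a mixture of C3′ epimers. The fallback makes the reduction stereoconvergent; it sets out from enynone 18 and comes back at iodide palmitate 22. Luche reduction (NaBH4, CeCl3·7H2O, MeOH, −40 °C) gives both carbinol epimers, which are separated. The trans epimer is 19 and continues as planned. The cis epimer, (1S,4R)-4-[(1E)-but-1-en-3-yn-1-yl]-3,5,5-trimethylcyclohex-2-en-1-ol F1, is taken through the same methylalumination–iodination to the cis hydroxy dienyl iodide F2. Mitsunobu esterification with palmitic acid (PPh3, DIAD, toluene, 0 °C) then inverts C3′ and installs the ester in one operation, giving 22.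

Step 15. Zerovalent palladium may ionise the allylic C3′ palmitate, the base may cleave an ester, or the polyenyl boronate may protodeboronate before it transmetalates. The fallback is a base-free Stille coupling with reversed polarity and the allylic oxygen left free; it sets out from aldehyde 12 and hydroxy iodide 21 and comes back at target 23. Takai iodo-olefination of 12 (CHI3, CrCl2, THF, 0 °C) gives the C26 (E)-polyenyl iodide F3, used at once. Iodine–lithium exchange on 21 (t-BuLi, 3.2 equiv, Et2O, −78 °C) and quenching with Bu3SnCl give the hydroxy dienylstannane F4. Coupling (Pd2(dba)3, AsPh3, THF/DMF, 25 °C, dark) gives lutein 3-palmitate F5, and acylation of its allylic hydroxyl (palmitoyl chloride, pyridine, DMAP, CH2Cl2, 0 °C) gives 23.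

**Further compounds**

F1 | step 12 | (1S,4R)-4-[(1E)-but-1-en-3-yn-1-yl]-3,5,5-trimethylcyclohex-2-en-1-ol | C#C/C=C/[C@H]1C(C)=C[C@@H](O)CC1(C)C
F2 | step 12 | (1S,4R)-4-[(1E,3E)-4-iodo-3-methylbuta-1,3-dien-1-yl]-3,5,5-trimethylcyclohex-2-en-1-ol | I/C=C(C)/C=C/[C@H]1C(C)=C[C@@H](O)CC1(C)C
F3 | step 15 | (1R)-4-[(1E,3E,5E,7E,9E,11E,13E)-14-iodo-3,7,12-trimethyltetradeca-1,3,5,7,9,11,13-heptaen-1-yl]-3,5,5-trimethylcyclohex-3-en-1-yl hexadecanoate | CCCCCCCCCCCCCCCC(=O)O[C@@H]1CC(C)=C(/C=C/C(C)=C/C=C/C(C)=C/C=C/C=C(C)/C=C/I)C(C)(C)C1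
F4 | step 15 | (1R,4R)-3,5,5-trimethyl-4-[(1E,3E)-3-methyl-4-(tributylstannyl)buta-1,3-dien-1-yl]cyclohex-2-en-1-ol | CCCC[Sn](CCCC)(CCCC)/C=C(C)/C=C/[C@H]1C(C)=C[C@H](O)CC1(C)C
F5 | step 15 | (3R,3′R,6′R)-lutein 3-palmitate (3′-hydroxyl free) | CCCCCCCCCCCCCCCC(=O)O[C@@H]1CC(C)=C(/C=C/C(C)=C/C=C/C(C)=C/C=C/C=C(C)/C=C/C=C(C)/C=C/[C@H]2C(C)=C[C@H](O)CC2(C)C)C(C)(C)C1
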